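**Plan**
- Retrosynthesis: the six aryl C–Br bonds are removed first, then each catechol ring is taken back to a cyclohex-4-ene-cis-1,2-diol and cut at C3–C4 and C5–C6 (ring numbering: C1 carries the CH2O arm, C2/C3/C6 carry Br, C4/C5 carry OH).
- Enabling feature: in each ring, C4–C5 with its two adjacent oxygens is a cis-dioxygenated two-carbon dienophile (vinylene carbonate). C6–C1–C2–C3, with the CH2O arm on C1, is a 2-substituted buta-1,3-diene, so the central CH2–O–CH2 ether is a bis-diene.
- Forward order: the ether C–O bond is made first (Williamson), the two vinyl groups are attached by a twofold Kumada coupling, and both carbocycles then arise together in a double Diels–Alder reaction. Carbonate removal, oxidation with aromatisation and sixfold bromination follow.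
- Stereochemistry: the target is achiral. The cycloaddition sets four transient stereocentres, cis within each ring because the dienophile is Z; the cross-ring relationship is uncontrolled and irrelevant, since aromatisation destroys all four.

Key step: step 3

Assumption: the target has no stereocentre, so the "single enantiomer" is simply the one achiral constitution shown and nothing has to be resolved.

**Route**

Step 1
Reactants: 1 2-bromoprop-2-en-1-ol (2-bromoallyl alcohol); 2 2,3-dibromoprop-1-ene
Product: 3 bis(2-bromoprop-2-en-1-yl) ether
Conditions: NaH (1.1 equiv), THF, 0 °C; then 2 (1.1 equiv), Bu4NI (5 mol%), 0 °C → rt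
Reagents that add atoms: 2,3-dibromoprop-1-ene (2), C=C(Br)CBr
Why: Williamson ether synthesis, in which the primary alkoxide of 1 displaces the allylic bromide of 2 by SN2 while the vinylic C–Br bonds of both partners are inert to alkoxide at this temperature; no stereocentre is formed.

Step 2
Reactants: 3 bis(2-bromoprop-2-en-1-yl) ether; 4 vinylmagnesium bromide
Product: 5 bis(2-methylidenebut-3-en-1-yl) ether (the bis-diene)
Conditions: CH2=CHMgBr (2.6 equiv, THF), Pd(PPh3)4 (3 mol%), THF, 0 °C → rt; aq. NH4Cl; BHT added before cold concentration, product stored at −20 °C
Reagents that add atoms: vinylmagnesium bromide (4), C=C[Mg]Br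
Why: Twofold Kumada–Corriu coupling (oxidative addition of Pd(0) into each 1,1-disubstituted alkenyl bromide, transmetalation with the vinyl Grignard reagent, reductive elimination), the standard way from 2-bromoallyl compounds to 2-substituted butadienes; the dialkyl ether is inert to the Grignard reagent and no stereocentre is formed.

Step 3
Reactants: 5 bis(2-methylidenebut-3-en-1-yl) ether; 6 vinylene carbonate
Product: 7 5,5'-[oxybis(methylene)]bis(cis-3a,4,7,7a-tetrahydro-1,3-benzodioxol-2-one), the bis-carbonate
Conditions: 6 (20 equiv, neat, as solvent), BHT (5 mol%), sealed tube, 175 °C, 18 h; excess 6 distilled off in vacuo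
Reagents that add atoms: vinylene carbonate (6), O=C1OC=CO1
Why: Each diene unit of 5 adds one molecule of 6 in a concerted, thermally allowed [π4s+π2s] cycloaddition that forms C3–C4 and C5–C6 of its ring (four C–C bonds in all) and leaves the new ring alkene at C1=C2. The closest known reaction type is the thermal Diels–Alder addition of vinylene carbonate to butadiene, isoprene and other 2-substituted butadienes at 160–180 °C. Both carbocycles close in the intermolecular [4+2] mode as six-membered rings, each cis-fused to the five-membered carbonate brought in by the dienophile. The two stereocentres of each ring (C4, C5) are set cis by suprafacial addition to the Z dienophile, whereas the relationship between the rings is not controlled, so a mixture of the meso and racemic bis-adducts is expected and is carried on as such because step 5 erases all four centres. No regioselectivity is needed with a symmetric dienophile; the selectivity required is cross-cycloaddition in preference to diene–diene addition and radical polymerisation, and it is secured by the large excess of 6 as solvent, by the radical inhibitor, and by the short tether at the diene 2-positions, which would force a strained bridgehead alkene in any intramolecular diene–diene addition.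

Step 4
Reactants: 7 the bis-carbonate
Product: 8 4,4'-[oxybis(methylene)]bis(cyclohex-4-ene-cis-1,2-diol), the tetraol
Conditions: K2CO3 (0.2 equiv), MeOH, rt; Amberlyst-15 (H+ form), filter, concentrate
Reagents that add atoms: none
Why: Base-catalysed transesterification (methanolysis) of the cyclic carbonates breaks only acyl C–O bonds, so both cis-diols are released with their configuration intact and the allylic ether and ring alkenes are untouched.

Step 5
Reactants: 8 the tetraol
Product: 10 bis(3,4-dihydroxybenzyl) ether, via tetraketone 9 (not isolated)
Conditions: DMSO (12 equiv), (CF3CO)2O (5 equiv), CH2Cl2, −60 °C; 8 in DMSO–CH2Cl2, −60 °C, 1.5 h; Et3N (12 equiv), −60 °C → rt; pH 5 phosphate buffer work-up under N2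
Reagents that add atoms: none
Why: Swern-type oxidation with trifluoroacetic anhydride-activated DMSO is the established variant for turning vicinal diols, including vinylene carbonate-derived cis-diols, into 1,2-diones without C–C cleavage, and each cyclohex-4-ene-1,2-dione ring of 9 is a non-aromatic keto tautomer of a catechol that should enolise twice under triethylamine to the arene, removing all four stereocentres.

Step 6
Reactants: 10 bis(3,4-dihydroxybenzyl) ether; 11 N-bromosuccinimide
Product: 12 bis(2,3,6-tribromo-4,5-dihydroxybenzyl) ether (target)
Conditions: NBS (6.1 equiv, in portions), MeCN, −20 °C → rt, dark, N2; aq. Na2S2O3/ascorbic acid, EtOAc; no alcoholic solvents in work-up or purification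
Reagents that add atoms: N-bromosuccinimide (11), O=C1CCC(=O)N1Br
Why: Electrophilic aromatic bromination should fill all three open positions of each ring, since C3 and C6 are ortho to the C4 and C5 hydroxyls and C2 is para to the C5 hydroxyl, and NBS leaves only neutral succinimide, so the acid-labile p-hydroxybenzyl ether is not exposed to stoichiometric HBr.

**Compound list**

1 | 2-bromoprop-2-en-1-ol (2-bromoallyl alcohol) | OCC(Br)=C | starting material
2 | 2,3-dibromoprop-1-ene | C=C(Br)CBr | starting material
3 | bis(2-bromoprop-2-en-1-yl) ether | C=C(Br)COCC(Br)=C | intermediate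
4 | vinylmagnesium bromide (solution in THF) | C=C[Mg]Br | starting material
5 | bis(2-methylidenebut-3-en-1-yl) ether (bis-diene) | C=CC(=C)COCC(=C)C=C | intermediate
6 | vinylene carbonate (1,3-dioxol-2-one) | O=C1OC=CO1 | starting material
7 | 5,5'-[oxybis(methylene)]bis(cis-3a,4,7,7a-tetrahydro-1,3-benzodioxol-2-one); cis fusion (3aR*,7aS*) in each half, expected as a mixture of meso and racemic cross-ring diastereomers, meso form drawn | O=C1O[C@H]2CC=C(COCC3=CC[C@H]4OC(=O)O[C@H]4C3)C[C@H]2O1 | intermediate
8 | 4,4'-[oxybis(methylene)]bis(cyclohex-4-ene-1,2-diol); cis (1R*,2S*) in each ring, same diastereomer mixture, meso form drawn | O[C@H]1CC=C(COCC2=CC[C@@H](O)[C@@H](O)C2)C[C@H]1O | intermediate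
9 | 4,4'-[oxybis(methylene)]bis(cyclohex-4-ene-1,2-dione) (tetraketone; formed in the flask in step 5, not isolated) | O=C1CC=C(COCC2=CCC(=O)C(=O)C2)CC1=O | intermediate
10 | bis(3,4-dihydroxybenzyl) ether, 4,4'-[oxybis(methylene)]bis(benzene-1,2-diol) | Oc1ccc(COCc2ccc(O)c(O)c2)cc1O | intermediate
11 | N-bromosuccinimide | O=C1CCC(=O)N1Br | starting material
12 | bis(2,3,6-tribromo-4,5-dihydroxybenzyl) ether, 5,5'-[oxybis(methylene)]bis(3,4,6-tribromobenzene-1,2-diol); achiral | Oc1c(O)c(Br)c(COCc2c(Br)c(O)c(O)c(Br)c2Br)c(Br)c1Br | target

**Step count and risks**

Total steps: 6. Longest linear sequence: 6 steps (from 1 to 12).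

Steps most likely to fail, riskiest first:

Step 6 (sixfold bromination). The p-hydroxybenzylic C–O bond may ionise to a quinone methide under traces of acid. The catechol may be oxidised to an o-quinone instead of being substituted. Ipso attack at C1 may expel the CH2O arm, or substitution may stall at the hindered C2 position. The fallback sets out from 10 and returns at 12. It lets the ether break and rebuilds it afterwards. Excess Br2 in unbuffered AcOH should tribrominate each ring of 10 while the HBr formed cleaves the benzylic ether, giving two molecules of 2,3,6-tribromo-4,5-dihydroxybenzyl bromide F1. Hydrolysis in aqueous acetone should give 2,3,6-tribromo-4,5-dihydroxybenzyl alcohol F2. Acid-catalysed dehydrative self-etherification of F2 (cat. TsOH, MeNO2, 4 Å sieves), a known path for p-hydroxybenzyl alcohols through the quinone methide, should then give 12.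

Step 5 (oxidation and aromatisation). The freshly formed catechol may be captured by leftover activated DMSO (ortho-methylthiomethylation). Trifluoroacetylation may compete with oxidation, or the oxidation may stall at the α-ketol. The fallback sets out from 8 and returns at 10. It replaces activated DMSO by hypervalent iodine and makes over-oxidation deliberate. IBX (excess, DMSO, rt) is known to oxidise 1,2-diols to 1,2-diones without C–C cleavage and catechols to o-quinones. It should therefore take 8 through the catechol to 4,4'-[oxybis(methylene)]bis(cyclohexa-3,5-diene-1,2-dione) F3, which is reduced in the same flask with aqueous Na2S2O4 to 10.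

Step 3 (double Diels–Alder). Diene–diene cycloaddition and radical oligomerisation of the bifunctional diene may outpace the sluggish dienophile and give cross-linked material, or 5 may be lost on storage. The fallback sets out from 6 and returns at 7. It uses a masked diene that is released in the flask. Commercial 3-methyl-3-sulfolene F4 is brominated at the allylic methyl group (NBS, (BzO)2, CHCl3, reflux) to 3-(bromomethyl)-3-sulfolene F5. Part of F5 is hydrolysed (aq. acetone, NaHCO3) to 3-(hydroxymethyl)-3-sulfolene F6. Ag2O-mediated etherification of F6 with F5 (CH2Cl2, dark) gives 3,3'-[oxybis(methylene)]bis(3-sulfolene) F7. This crystalline bis-sulfolene is added slowly to neat 6 with BHT at about 160 °C. Cheletropic loss of SO2 then frees 5 only at low stationary concentration, where it should be trapped at once to give 7.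

**Further compounds**

F1 | step 6 | 3,4,6-tribromo-5-(bromomethyl)benzene-1,2-diol (2,3,6-tribromo-4,5-dihydroxybenzyl bromide) | Oc1c(O)c(Br)c(CBr)c(Br)c1Br
F2 | step 6 | 3,4,6-tribromo-5-(hydroxymethyl)benzene-1,2-diol (2,3,6-tribromo-4,5-dihydroxybenzyl alcohol) | Oc1c(O)c(Br)c(CO)c(Br)c1Br
F3 | step 5 | 4,4'-[oxybis(methylene)]bis(cyclohexa-3,5-diene-1,2-dione) | O=C1C=CC(COCC2=CC(=O)C(=O)C=C2)=CC1=O
F4 | step 3 | 3-methyl-2,5-dihydrothiophene 1,1-dioxide (3-methyl-3-sulfolene) | CC1=CCS(=O)(=O)C1
F5 | step 3 | 3-(bromomethyl)-2,5-dihydrothiophene 1,1-dioxide (3-(bromomethyl)-3-sulfolene) | BrCC1=CCS(=O)(=O)C1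
F6 | step 3 | 3-(hydroxymethyl)-2,5-dihydrothiophene 1,1-dioxide (3-(hydroxymethyl)-3-sulfolene) | OCC1=CCS(=O)(=O)C1
F7 | step 3 | 3,3'-[oxybis(methylene)]bis(2,5-dihydrothiophene 1,1-dioxide) | O=S1(=O)CC=C(COCC2=CCS(=O)(=O)C2)C1
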